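## The problem

Locants used in the discussion: ring A C1 (CO2H), C2 (ether oxygen), C3 (OH), C4 (Cl), C5 (OMe), C6 (H); ring B C1' (CO2H), C2' (ether oxygen), C3' (H), C4' (CH3), C5' (H), C6' (OH).

Target 18 is a diaryl ether whose oxygen bridges ring A C2 and ring B C2'. Three of the four positions ortho to that oxygen are substituted (C1 and C3 on ring A, C1' on ring B). An intermolecular ether synthesis would have to join a doubly ortho-substituted, electron-rich ring A partner to a hindered ring B partner. Ring A carries the contiguous array CO2H–OAr–OH–Cl–OMe, and the chlorine at C4 lies between two oxygens of which only the one at C5 is methylated, so late chlorination or late O-methylation each raise a regiochemical question. The molecule has no stereocentre; stereocentres that appear on the way control nothing in the product and only have to be removable. The ring B acid is a 2,6-dioxygenated benzoic acid that can lose CO2 in hot acid, the aryl chloride does not tolerate forcing hydrogenolysis, and the C5 methyl ether must survive the step that frees the C6' phenol. The enabling feature is the chain ring B carboxyl carbon–C1'–C2'–O–ring A C2. Bonding the carboxyl carbon to C2 closes a benzofuran-3(2H)-one in which C2 is a spiro carbon next to the C3 oxygen function as a ketone. The new C–C bond is then the central bond of a 1,3-diketone, and hydroxide can cut it again once ring A can aromatise.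

## Retrosynthesis

**18 from 17.** The last bond cut is the O–CH3 bond at ring B C6'. This ether is the only protecting group the route needs and comes from the starting arene 1. Its oxygen is ortho to the ring B carboxyl, so a chelating boron Lewis acid can pick it out, while the C5 methyl ether of ring A has no ortho carbonyl. Precursor 17 differs from 18 by one methyl group, and the forward step only has to be selective between two aryl methyl ethers.

**17 from 15.** The ring B carboxyl carbon is reconnected to ring A C2, which gives the spiro dienone 15 (a grisadienone). Cutting the ether C–O bond instead would call for the hindered intermolecular coupling described above. The chosen cut corresponds in the forward sense to a cleavage, not a coupling: hydroxide adds to the benzofuranone ketone, and ring A leaves as an aromatic phenoxide. The same base hydrolyses the ring A ester. The forward step has to attack the benzofuranone ketone in preference to the ring A carbonyl and its methoxy-bearing β-carbon; aromatisation supplies the bias.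

**15 from 13.** The C1=C6 double bond of ring A is taken out. This adds two stereocentres (C2 and C1), but it turns ring A into a cyclohexenone that a cycloaddition can assemble. The forward dehydrogenation has only one site available, because C2 is quaternary.

**13 from 8 and 11.** The C2–C3 and C6–C1 bonds are cut together in a retro-Diels–Alder sense. This leaves the 2-alkylidenebenzofuran-3-one 8 and the 2-chloro ketene-acetal diene 11. Against a stepwise Michael/Claisen construction, one cycloaddition makes both bonds, and the diene brings the C3 oxygen, the C4 chlorine and the C5 methoxy group already in order and already differentiated. Both fragments are small and achiral. The forward reaction must be regioselective: the CH2 terminus of the diene has to bond to the exocyclic carbon.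

**8 from 6 and 7.** The exocyclic C=C bond is cut to the benzofuranone 6 and methyl glyoxylate 7. An aldol condensation installs the future C1 with its carboxyl carbon at the correct oxidation level. Alkene geometry is of no consequence for 18.

**6 from 5, 4, 1 and 2.** The O–CH2 bond of the furanone is cut to the chloroketone phenol 5. The hindered C2–O bond of the target is thus made as an intramolecular alkylation at a primary carbon. Phenol 5 comes from the bis-methyl ether 4 by chelation-directed loss of one methyl group. Ketone 4 is cut at the aryl–acyl bond to the aryllithium 3, from 3,5-dimethoxytoluene 1, and the chloroacetyl donor 2. Lithiation between the two methoxy groups gives the 2,6-dioxygenated pattern that electrophilic acylation of 1 would not give cleanly.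

**11 from 10 and 9.** The O–Si bond and the γ C–H bond are cut to the enoate 10, and the O–CH3 bond of 10 is cut to methyl 2-chloro-3-oxobutanoate 9. The chlorine is bought in place, so no chlorination step is needed.

## Roads not taken

**Alternative 1: ring B from a 2-pyrone and an aryl ynol ether.** The cut removes the C1'–C2' and C3'–C4' bonds of ring B. In the forward sense, methyl 4-methoxy-6-methyl-2-oxo-2H-pyran-3-carboxylate A2 and the aryl ethynyl ether A3 undergo a Diels–Alder reaction, and the bridged lactone then extrudes its carboxyl bridge. This gives methyl 2-[2-(benzyloxy)-3-chloro-6-(1,3-dioxolan-2-yl)-4-methoxyphenoxy]-6-methoxy-4-methylbenzoate A1 directly as the arene.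
- Merits: no oxidation step is needed, the polarity is matched (the nucleophilic terminal carbon of A3 meets C6 of A2), and no spiro dienone has to be handled. In these respects it is cleaner than the chosen plan.
- Weak points: A3 must be made from the fully substituted ring A phenol A4, itself the product of several regiocontrolled aromatic substitutions with the chlorine placed between two oxygens. O-Ethynylation of a doubly ortho-substituted phenol is laborious, and aryl ynol ethers are thermally fragile at the temperatures 2-pyrones usually need.
- After the key step, A1 still needs the acetal unmasked and oxidised, the benzyl group removed beside an aryl chloride, the ring B methyl ether cleaved and a doubly ortho-substituted methyl ester hydrolysed.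
- Comparison: the chosen plan has its own fragile reagent (diene 11) and a dehydrogenation. Against that it sets a ring A built from acyclic carbons with the substituents in order, an ether bond made by a five-membered ring closure, and a ring B carboxyl released as the free acid.

**Alternative 2: ring A grown on the ether oxygen by Michael–Claisen annulation.** The cut removes the C1–C2 and C4–C5 bonds of ring A. The enolate of the aryloxyacetone A6 would add through its aryloxy-bearing carbon to dimethyl fumarate A7, and the methyl ketone would then condense on the distal ester. The product is methyl trans-2-[2-(tert-butoxycarbonyl)-3-methoxy-5-methylphenoxy]-3,5-dioxocyclohexane-1-carboxylate A5 (racemic).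
- Merits: the ether bond arises from a simple phenol O-alkylation, which is as easy as in the chosen plan. The reagents are robust and cheap, and the tert-butyl ester protects the ring B carboxyl orthogonally. On reagent stability this road is better.
- Weak points: the two enolisations of A6 must occur in the right order and at the right carbons. A5 is a cyclohexane-1,3-dione, so ring A must still be chlorinated at C4 and dehydrogenated, and its two nearly equivalent oxygens at C3 and C5 must be told apart so that only C5 is methylated. Steric bias from the neighbouring aryloxy group helps but does not secure this. Two ester cleavages and the ring B demethylation follow.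
- Comparison: the chosen plan sets against the robustness of A6 and A7 the fact that diene 11 delivers oxygen, chlorine and methoxy already differentiated, so the end game is three steps.

**Alternative 3: ring B by Diels–Alder reaction of an aryloxy ynoate.** The cut removes the C2'–C3' and C6'–C1' bonds of ring B. The vinylketene acetal A10 would add across the aryloxy ynoate A9, and the adduct would aromatise by β-elimination of the ketal methoxy group and desilylation. The product is methyl 3-(benzyloxy)-4-chloro-2-[3-hydroxy-2-(methoxycarbonyl)-5-methylphenoxy]-5-methoxybenzoate A8.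
- Merits: ring B appears aromatic with its C6' hydroxyl already free, so the final Lewis-acid demethylation of the chosen plan is not needed. The regiochemistry is polarity-matched. In the end game this road is better.
- Weak points: as in alternative 1, the pentasubstituted ring A phenol A11 must be prepared first by aromatic substitution chemistry. Its conversion into A9 is an addition–elimination at a hindered phenol oxygen. The alkyne of A9 is a push–pull system whose donor oxygen lowers its dienophilicity, and A10 is a less activated diene than 11. Afterwards two methyl esters, one of them a doubly ortho-substituted salicylate, must be hydrolysed and a benzyl ether removed without touching the aryl chloride.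
- Comparison: the chosen plan pays for its convergence with one oxidation and one demethylation, but it never has to make or functionalise a pentasubstituted phenol.

Key step: step 7

Remark: the target has no stereocentre; compounds 12, 13 and 14 are racemic and are drawn as one enantiomer only to show the relative configuration, and the systematic spiro names use their own locants (spiro carbon = ring A C2, 2' = C3, 3' = C4, 4' = C5, 5' = C6, 6' = C1).

## Route

Step 1
Reactants: 1 3,5-dimethoxytoluene; 2 2-chloro-N-methoxy-N-methylacetamide
Product: 4 2-chloro-1-(2,6-dimethoxy-4-methylphenyl)ethan-1-one, via (2,6-dimethoxy-4-methylphenyl)lithium 3 (not isolated)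
Conditions: n-BuLi, THF, 0 °C to rt; then inverse addition to 2, THF, −78 °C; aq. HCl
Reagents that add atoms: none
Why: Directed ortho-lithiation takes place at the ring position flanked by both methoxy groups, the most acidic C–H of 1. The aryllithium adds once to the N-methoxy-N-methylamide because the chelated tetrahedral adduct survives until the acidic quench (ketone synthesis from an N-methoxy-N-methylamide), so the α-chloroketone is not attacked a second time.

Step 2
Reactants: 4 2-chloro-1-(2,6-dimethoxy-4-methylphenyl)ethan-1-one
Product: 5 2-chloro-1-(2-hydroxy-6-methoxy-4-methylphenyl)ethan-1-one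
Conditions: BCl3, CH2Cl2, −78 to 0 °C; H2O
Reagents that add atoms: none
Why: Chelation-directed ether cleavage: BCl3 bridges the ketone oxygen and one ortho methoxy group, and chloride removes that methyl group. The aryloxyboron chelate formed ties up the carbonyl, so the second methoxy group should stay.

Step 3
Reactants: 5 2-chloro-1-(2-hydroxy-6-methoxy-4-methylphenyl)ethan-1-one
Product: 6 4-methoxy-6-methylbenzofuran-3(2H)-one
Conditions: NaOAc, MeOH, reflux
Reagents that add atoms: none
Why: Intramolecular Williamson etherification (5-exo-tet) of the phenoxide on the primary α-chloroketone. Acetate is basic enough for the phenol but too weak to promote self-condensation of the product.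

Step 4
Reactants: 6 4-methoxy-6-methylbenzofuran-3(2H)-one; 7 methyl glyoxylate
Product: 8 methyl (Z)-2-(4-methoxy-6-methyl-3-oxobenzofuran-2(3H)-ylidene)acetate
Conditions: cat. TsOH·H2O, PhMe, 80 °C, azeotropic removal of water
Reagents that add atoms: none
Why: Acid-catalysed aldol condensation of the readily enolised benzofuranone CH2 with a very electrophilic aldehyde, with dehydration driven by conjugation. The Z isomer (ester syn to the ring oxygen) is the thermodynamic one, as in aurones, and the geometry has no bearing on the target.

Step 5
Reactants: 9 methyl 2-chloro-3-oxobutanoate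
Product: 10 methyl 2-chloro-3-methoxybut-2-enoate (E/Z mixture)
Conditions: HC(OMe)3, cat. H2SO4, MeOH, rt to 50 °C; distillation
Reagents that add atoms: trimethyl orthoformate COC(OC)OC
Why: Acid-catalysed ketalisation of the ketone by the orthoformate, followed by loss of methanol on distillation, gives the conjugated methyl enol ether (enol-ether formation from a β-keto ester). The ester and the C–Cl bond are not affected.

Step 6
Reactants: 10 methyl 2-chloro-3-methoxybut-2-enoate (E/Z mixture)
Product: 11 2-chloro-1,3-dimethoxy-1-(trimethylsilyloxy)buta-1,3-diene (mixture of ketene acetal isomers)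
Conditions: LiN(i-Pr)2, THF, −78 °C; Me3SiCl, −78 to 0 °C; pentane, filtration, used directly
Reagents that add atoms: chlorotrimethylsilane C[Si](C)(C)Cl
Why: γ-Deprotonation of the β-methoxy enoate gives the extended enolate, which is trapped on oxygen by Me3SiCl; this is the standard preparation of 1,3-dioxygenated vinylogous silyl ketene acetals. The chlorine sits on an sp2 carbon and should be carried through at −78 °C.

Step 7
Reactants: 8 methyl (Z)-2-(4-methoxy-6-methyl-3-oxobenzofuran-2(3H)-ylidene)acetate; 11 2-chloro-1,3-dimethoxy-1-(trimethylsilyloxy)buta-1,3-diene
Product: 13 methyl (2R*,6'S*)-3'-chloro-4,4'-dimethoxy-6-methyl-2',3-dioxo-3H-spiro[1-benzofuran-2,1'-cyclohex-3'-ene]-6'-carboxylate (racemic; ring oxygen cis to the ester), via silyl methyl ketal cycloadduct 12 (not isolated)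
Conditions: PhMe, 80 °C, sealed under Ar, excess 11; then 0.5 M HCl, THF, 0 °C
Reagents that add atoms: none
Why: This is a thermal, normal-electron-demand [4+2] cycloaddition of the electron-rich trioxygenated diene to the doubly activated exocyclic alkene, concerted but asynchronous; it is the same reaction type as the known spiroannulation of 2-alkylidenebenzofuran-3-ones with oxygenated ketene-acetal dienes to grisans. Ring A closes within the cycloaddition: the CH2 terminus of the diene bonds first to the exocyclic carbon (C6–C1), and the ketene-acetal carbon then bonds to the ring carbon (C2–C3), so the six-membered ring is completed by the second bond of the same event. The selectivity needed is regiochemical. Attack at the exocyclic carbon is β to the ketone and develops aromatic benzofuran-3-olate character, whereas attack at the ring carbon would give only an ester enolate, would build the quaternary centre in the leading bond and would break the O–C=C–CO2Me conjugation, so the ketone should outrank the ester. The two new stereocentres (spiro C2 and C1) follow from suprafacial addition to the Z alkene, which places the ring oxygen and the ester cis; no facial control is needed because 13 is racemic and both centres are removed in steps 8 and 9. No Lewis acid is used, so that a stepwise Mukaiyama–Michael addition, which could not close to the non-enolisable 1,3-diketone, is not favoured. Cold dilute acid converts the mixed silyl methyl ketal into the C3 ketone and leaves the vinylogous ester intact. The chlorine is a spectator on the diene and ends at C4 between the C3 carbonyl and the C5 methoxy group.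

Step 8
Reactants: 13 methyl (2R*,6'S*)-3'-chloro-4,4'-dimethoxy-6-methyl-2',3-dioxo-3H-spiro[1-benzofuran-2,1'-cyclohex-3'-ene]-6'-carboxylate
Product: 15 methyl 3'-chloro-4,4'-dimethoxy-6-methyl-2',3-dioxo-3H-spiro[1-benzofuran-2,1'-cyclohexa-3',5'-diene]-6'-carboxylate (racemic), via silyl dienol ether 14 (not isolated)
Conditions: Me3SiOTf, Et3N, CH2Cl2, 0 °C; then DDQ, PhH, rt
Reagents that add atoms: none
Why: Soft enolisation can only remove a C6 proton because C2 is quaternary, and gives the 2-silyloxy diene. DDQ then abstracts the allylic hydride at C1, forming a cation stabilised by the methoxy and silyloxy groups that loses the silyl group. This is γ,δ-dehydrogenation of an enone through its dienol ether, as used to turn steroidal 4-en-3-ones into 4,6-dien-3-ones; it removes the C1 stereocentre.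

Step 9
Reactants: 15 methyl 3'-chloro-4,4'-dimethoxy-6-methyl-2',3-dioxo-3H-spiro[1-benzofuran-2,1'-cyclohexa-3',5'-diene]-6'-carboxylate
Product: 17 2-(2-carboxy-3-methoxy-5-methylphenoxy)-4-chloro-3-hydroxy-5-methoxybenzoic acid, via ring-opened monomethyl ester 16 (not isolated)
Conditions: NaOH, H2O/THF, 0 to 50 °C; then HCl to pH 1, 0 °C
Reagents that add atoms: sodium hydroxide [Na+].[OH-]
Why: Hydroxide adds to the benzofuranone ketone and the tetrahedral intermediate expels ring A C2 as part of an aromatic phenoxide. This is a retro-Claisen cleavage of a non-enolisable 1,3-diketone driven by aromatisation, the known opening of grisadienones to diphenyl ether acids. The same base then saponifies the ring A ester, and the spiro stereocentre disappears.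

Step 10
Reactants: 17 2-(2-carboxy-3-methoxy-5-methylphenoxy)-4-chloro-3-hydroxy-5-methoxybenzoic acid
Product: 18 2-(2-carboxy-3-hydroxy-5-methylphenoxy)-4-chloro-3-hydroxy-5-methoxybenzoic acid
Conditions: BCl3 (excess), CH2Cl2, −78 to 0 °C; H2O
Reagents that add atoms: none
Why: Chelation-directed demethylation: boron bridges the ring B carboxyl oxygen and the ortho methoxy group, and chloride removes the methyl group. The ring A methoxy group has no ortho carbonyl and should not be cleaved at this temperature, and keeping the mixture at or below 0 °C guards the 2,6-dioxygenated benzoic acid against decarboxylation.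

## Compound list

1 | 3,5-dimethoxytoluene | COc1cc(C)cc(OC)c1 | starting material
2 | 2-chloro-N-methoxy-N-methylacetamide | CON(C)C(=O)CCl | starting material
3 | (2,6-dimethoxy-4-methylphenyl)lithium | [Li]c1c(OC)cc(C)cc1OC | intermediate
4 | 2-chloro-1-(2,6-dimethoxy-4-methylphenyl)ethan-1-one | COc1cc(C)cc(OC)c1C(=O)CCl | intermediate
5 | 2-chloro-1-(2-hydroxy-6-methoxy-4-methylphenyl)ethan-1-one | COc1cc(C)cc(O)c1C(=O)CCl | intermediate
6 | 4-methoxy-6-methylbenzofuran-3(2H)-one | COc1cc(C)cc2OCC(=O)c12 | intermediate
7 | methyl glyoxylate | COC(=O)C=O | starting material
8 | methyl (Z)-2-(4-methoxy-6-methyl-3-oxobenzofuran-2(3H)-ylidene)acetate | COC(=O)/C=C1\Oc2cc(C)cc(OC)c2C1=O | intermediate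
9 | methyl 2-chloro-3-oxobutanoate | COC(=O)C(Cl)C(C)=O | starting material
10 | methyl 2-chloro-3-methoxybut-2-enoate (E/Z mixture) | COC(=O)C(Cl)=C(C)OC | intermediate
11 | 2-chloro-1,3-dimethoxy-1-(trimethylsilyloxy)buta-1,3-diene (mixture of ketene acetal isomers) | COC(O[Si](C)(C)C)=C(Cl)C(OC)=C | intermediate
12 | methyl 3'-chloro-2',4,4'-trimethoxy-6-methyl-3-oxo-2'-(trimethylsilyloxy)-3H-spiro[1-benzofuran-2,1'-cyclohex-3'-ene]-6'-carboxylate (racemic; ring oxygen cis to the ester; both epimers at the ketal carbon) | O=C1c2c(OC)cc(C)cc2O[C@@]13C(OC)(O[Si](C)(C)C)C(Cl)=C(OC)C[C@@H]3C(=O)OC | intermediate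
13 | methyl (2R*,6'S*)-3'-chloro-4,4'-dimethoxy-6-methyl-2',3-dioxo-3H-spiro[1-benzofuran-2,1'-cyclohex-3'-ene]-6'-carboxylate (racemic; ring oxygen cis to the ester) | O=C1c2c(OC)cc(C)cc2O[C@@]13C(=O)C(Cl)=C(OC)C[C@@H]3C(=O)OC | intermediate
14 | methyl 3'-chloro-4,4'-dimethoxy-6-methyl-3-oxo-2'-(trimethylsilyloxy)-3H-spiro[1-benzofuran-2,1'-cyclohexa-2',4'-diene]-6'-carboxylate (racemic; relative configuration as in 13) | O=C1c2c(OC)cc(C)cc2O[C@@]13C(O[Si](C)(C)C)=C(Cl)C(OC)=C[C@@H]3C(=O)OC | intermediate
15 | methyl 3'-chloro-4,4'-dimethoxy-6-methyl-2',3-dioxo-3H-spiro[1-benzofuran-2,1'-cyclohexa-3',5'-diene]-6'-carboxylate (racemic) | O=C1c2c(OC)cc(C)cc2OC13C(=O)C(Cl)=C(OC)C=C3C(=O)OC | intermediate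
16 | 2-[3-chloro-2-hydroxy-4-methoxy-6-(methoxycarbonyl)phenoxy]-6-methoxy-4-methylbenzoic acid (present as its sodium salt) | COC(=O)c1cc(OC)c(Cl)c(O)c1Oc1cc(C)cc(OC)c1C(=O)O | intermediate
17 | 2-(2-carboxy-3-methoxy-5-methylphenoxy)-4-chloro-3-hydroxy-5-methoxybenzoic acid | COc1cc(C(=O)O)c(Oc2cc(C)cc(OC)c2C(=O)O)c(O)c1Cl | intermediate
18 | 2-(2-carboxy-3-hydroxy-5-methylphenoxy)-4-chloro-3-hydroxy-5-methoxybenzoic acid | COc1cc(C(=O)O)c(Oc2cc(C)cc(O)c2C(=O)O)c(O)c1Cl | target

## Step count and least certain steps

Total step count: 10. Longest linear sequence: 8 steps (steps 1 to 4 and 7 to 10); steps 5 and 6 form the two-step diene branch.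

**Step 7 (key step).** The cycloaddition may stall or stop at an open Michael-type adduct, because the chlorine lowers the nucleophilicity of the diene and crowds its s-cis conformation. Regiocontrol may also erode, because the ester on the exocyclic carbon pulls against the ketone. The fallback sets out from 8 and moves the chlorine to a later step. Purchased methyl (E)-3-methoxybut-2-enoate F1 is converted with LiN(i-Pr)2 and Me3SiCl into the chlorine-free diene 1,3-dimethoxy-1-(trimethylsilyloxy)buta-1,3-diene F2, a diene of the class already proven on alkylidenebenzofuranones. Cycloaddition to 8 gives the silyl methyl ketal cycloadduct F3, and acidic work-up gives methyl 4,4'-dimethoxy-6-methyl-2',3-dioxo-3H-spiro[1-benzofuran-2,1'-cyclohex-3'-ene]-6'-carboxylate F4 (racemic, ring oxygen cis to the ester). Electrophilic chlorination of F4 with N-chlorosuccinimide at the nucleophilic α-carbon of the vinylogous ester then returns to the route at 13.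

**Step 6.** Decomposition of the lithium α-chloro dienolate before it is silylated, or C-silylation, would leave no usable diene; hydrolysis of 11 during handling is the second hazard. The fallback sets out from 9 and uses the known class of 2-chloro-1,3-bis(silyloxy) dienes. Silylation of 9 with Me3SiCl and Et3N gives methyl 2-chloro-3-(trimethylsilyloxy)but-2-enoate F5, and LiN(i-Pr)2 with Me3SiCl converts it into 2-chloro-1-methoxy-1,3-bis(trimethylsilyloxy)buta-1,3-diene F6. Cycloaddition of F6 to 8 gives the bis-silyl cycloadduct F7, and acidic work-up gives the enolised chloro dione methyl 3'-chloro-4'-hydroxy-4-methoxy-6-methyl-2',3-dioxo-3H-spiro[1-benzofuran-2,1'-cyclohex-3'-ene]-6'-carboxylate F8. O-Methylation of F8 with Me3SiCHN2 in MeOH/PhMe, expected to favour the oxygen remote from the quaternary spiro carbon, returns to the route at 13; the regioisomeric enol ether would have to be separated.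

**Step 8.** Hydride abstraction at C1 may be slow, because that C–H is tertiary, α to an ester and next to the spiro centre; the quinone may instead add to the silyl dienol ether. The fallback sets out from 14 and replaces hydride abstraction by bromination and elimination. N-Bromosuccinimide brominates the dienol ether at C6 to give methyl 5'-bromo-3'-chloro-4,4'-dimethoxy-6-methyl-2',3-dioxo-3H-spiro[1-benzofuran-2,1'-cyclohex-3'-ene]-6'-carboxylate F9. DBU then removes HBr through the ester enolate (E1cB), which returns to the route at 15.

**Step 9.** Hydroxide may add to the methoxy-bearing carbon C5 of the dienone (addition–elimination with loss of the methyl enol ether) or to the ring A carbonyl, in competition with addition to the benzofuranone ketone. The fallback sets out from 15 and uses electrophilic instead of nucleophilic activation. Aqueous acid (CF3CO2H/H2O) hydrates the benzofuranone ketone and the protonated dienone acts as the electron sink for C–C cleavage, the acid-mediated opening known for grisadienones. This gives 16 as an isolated compound, and mild saponification of its ring A ester with LiOH returns to the route at 17.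

**Step 10.** Ether cleavage may be incomplete or unselective, because the triacidic substrate consumes the Lewis acid and dissolves poorly; prolonged exposure risks decarboxylation of the ring B acid. The fallback sets out from 17 and runs the demethylation on an ester. MeI and KHCO3 in DMF esterify both carboxyl groups to methyl 4-chloro-3-hydroxy-5-methoxy-2-[3-methoxy-2-(methoxycarbonyl)-5-methylphenoxy]benzoate F10. BCl3 then cleaves the ring B methyl ether ortho to the ester, the best-precedented substrate type, to give methyl 4-chloro-3-hydroxy-2-[3-hydroxy-2-(methoxycarbonyl)-5-methylphenoxy]-5-methoxybenzoate F11. Saponification of both esters with NaOH in H2O/dioxane at 60 °C returns to the route at 18.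

## Further compounds

F1 | step 7 | methyl (E)-3-methoxybut-2-enoate (purchased) | CO/C(C)=C/C(=O)OC
F2 | step 7 | 1,3-dimethoxy-1-(trimethylsilyloxy)buta-1,3-diene | COC(O[Si](C)(C)C)=CC(OC)=C
F3 | step 7 | methyl 2',4,4'-trimethoxy-6-methyl-3-oxo-2'-(trimethylsilyloxy)-3H-spiro[1-benzofuran-2,1'-cyclohex-3'-ene]-6'-carboxylate (racemic; ring oxygen cis to the ester; both ketal epimers) | O=C1c2c(OC)cc(C)cc2O[C@@]13C(OC)(O[Si](C)(C)C)C=C(OC)C[C@@H]3C(=O)OC
F4 | step 7 | methyl 4,4'-dimethoxy-6-methyl-2',3-dioxo-3H-spiro[1-benzofuran-2,1'-cyclohex-3'-ene]-6'-carboxylate (racemic; ring oxygen cis to the ester) | O=C1c2c(OC)cc(C)cc2O[C@@]13C(=O)C=C(OC)C[C@@H]3C(=O)OC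
F5 | step 6 | methyl 2-chloro-3-(trimethylsilyloxy)but-2-enoate | COC(=O)C(Cl)=C(C)O[Si](C)(C)C
F6 | step 6 | 2-chloro-1-methoxy-1,3-bis(trimethylsilyloxy)buta-1,3-diene | COC(O[Si](C)(C)C)=C(Cl)C(O[Si](C)(C)C)=C
F7 | step 6 | methyl 3'-chloro-2',4-dimethoxy-6-methyl-3-oxo-2',4'-bis(trimethylsilyloxy)-3H-spiro[1-benzofuran-2,1'-cyclohex-3'-ene]-6'-carboxylate (racemic; ring oxygen cis to the ester; both ketal epimers) | O=C1c2c(OC)cc(C)cc2O[C@@]13C(OC)(O[Si](C)(C)C)C(Cl)=C(O[Si](C)(C)C)C[C@@H]3C(=O)OC
F8 | step 6 | methyl 3'-chloro-4'-hydroxy-4-methoxy-6-methyl-2',3-dioxo-3H-spiro[1-benzofuran-2,1'-cyclohex-3'-ene]-6'-carboxylate (racemic; ring oxygen cis to the ester; enol form of the 2',4'-dione) | O=C1c2c(OC)cc(C)cc2O[C@@]13C(=O)C(Cl)=C(O)C[C@@H]3C(=O)OC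
F9 | step 8 | methyl 5'-bromo-3'-chloro-4,4'-dimethoxy-6-methyl-2',3-dioxo-3H-spiro[1-benzofuran-2,1'-cyclohex-3'-ene]-6'-carboxylate (racemic; bromide epimers) | O=C1c2c(OC)cc(C)cc2O[C@@]13C(=O)C(Cl)=C(OC)C(Br)[C@@H]3C(=O)OC
F0 | step 9 | none | none
F10 | step 10 | methyl 4-chloro-3-hydroxy-5-methoxy-2-[3-methoxy-2-(methoxycarbonyl)-5-methylphenoxy]benzoate | COC(=O)c1cc(OC)c(Cl)c(O)c1Oc1cc(C)cc(OC)c1C(=O)OC
F11 | step 10 | methyl 4-chloro-3-hydroxy-2-[3-hydroxy-2-(methoxycarbonyl)-5-methylphenoxy]-5-methoxybenzoate | COC(=O)c1cc(OC)c(Cl)c(O)c1Oc1cc(C)cc(O)c1C(=O)OC
A1 | alternative 1 | methyl 2-[2-(benzyloxy)-3-chloro-6-(1,3-dioxolan-2-yl)-4-methoxyphenoxy]-6-methoxy-4-methylbenzoate | COC(=O)c1c(OC)cc(C)cc1Oc1c(C2OCCO2)cc(OC)c(Cl)c1OCc1ccccc1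
A2 | alternative 1 | methyl 4-methoxy-6-methyl-2-oxo-2H-pyran-3-carboxylate | COC(=O)C1=C(OC)C=C(C)OC1=O
A3 | alternative 1 | 2-[3-(benzyloxy)-4-chloro-2-(ethynyloxy)-5-methoxyphenyl]-1,3-dioxolane | C#COc1c(C2OCCO2)cc(OC)c(Cl)c1OCc1ccccc1
A4 | alternative 1 | 2-(benzyloxy)-3-chloro-6-(1,3-dioxolan-2-yl)-4-methoxyphenol | Oc1c(C2OCCO2)cc(OC)c(Cl)c1OCc1ccccc1
A5 | alternative 2 | methyl trans-2-[2-(tert-butoxycarbonyl)-3-methoxy-5-methylphenoxy]-3,5-dioxocyclohexane-1-carboxylate (racemic) | COC(=O)[C@@H]1CC(=O)CC(=O)[C@H]1Oc1cc(C)cc(OC)c1C(=O)OC(C)(C)C
A6 | alternative 2 | tert-butyl 2-methoxy-4-methyl-6-(2-oxopropoxy)benzoate | CC(=O)COc1cc(C)cc(OC)c1C(=O)OC(C)(C)C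
A7 | alternative 2 | dimethyl fumarate | COC(=O)/C=C/C(=O)OC
A8 | alternative 3 | methyl 3-(benzyloxy)-4-chloro-2-[3-hydroxy-2-(methoxycarbonyl)-5-methylphenoxy]-5-methoxybenzoate | COC(=O)c1cc(OC)c(Cl)c(OCc2ccccc2)c1Oc1cc(C)cc(O)c1C(=O)OC
A9 | alternative 3 | methyl 3-(benzyloxy)-4-chloro-5-methoxy-2-[(3-methoxy-3-oxoprop-1-yn-1-yl)oxy]benzoate | COC(=O)C#COc1c(C(=O)OC)cc(OC)c(Cl)c1OCc1ccccc1
A10 | alternative 3 | 1-methoxy-3-methyl-1-(trimethylsilyloxy)buta-1,3-diene | COC(O[Si](C)(C)C)=CC(C)=C
A11 | alternative 3 | methyl 3-(benzyloxy)-4-chloro-2-hydroxy-5-methoxybenzoate | COC(=O)c1cc(OC)c(Cl)c(OCc2ccccc2)c1O
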